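Ring A is disconnected at C1–C2. Its quaternary carbon C4 sits between the carbonyl carbons C3 and C5, and the two halves of the ring differ only at C2 (methylene bridge) and C6 (butanoyl). An achiral heptanedioate with two enantiotopic keto-ester arms on C4 therefore already contains all six ring carbons. A magnesium bis(oxazoline)-catalysed, enantiotopic-group-selective Dieckmann condensation closes ring A, forms C1–C2 and sets C4 in one operation. The precursor is diallyl 4-methyl-4-prenyl-3,5-dioxoheptanedioate; allyl esters are chosen so that the C2 ester can later be removed with zerovalent palladium under neutral conditions. Butanoylation at C6, decarboxylation and Mannich-type bridging to the aryl ketone finish the synthesis.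

Key step: step 5

Numbering: in ring A, C1 is the ring ketone carbon between the two substituted carbons, C2 finally carries the methylene bridge, C4 is the quaternary carbon, C6 finally carries the butanoyl group; prenyl means 3-methylbut-2-en-1-yl.
Assumption 1: each enolised trione is drawn as one tautomer and its CIP descriptor refers to that drawing; the spatial arrangement at C4 is the same from 8 to 20 (ester-bearing carbon of 8 becomes C2, its unsubstituted carbon becomes C6), although the descriptor changes with the ring substituents (S in 8, 11, 12 and 19; R in 10, 13, 18 and 20).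
Assumption 2: whichever ligand enantiomer favours the arm that gives 8 as drawn is taken; the sense of induction cannot be predicted with certainty, and both enantiomers are equally available.
Assumption 3: enolate salts formed under basic conditions are counted as the parent compound, which is released on acidic work-up.

Step 1
Reactants: 1 dimethyl methylmalonate; 2 1-bromo-3-methylbut-2-ene
Product: 3 dimethyl 2-methyl-2-(3-methylbut-2-en-1-yl)propanedioate
Conditions: NaH (1.1 equiv), THF, 0 °C; then 2, 0 °C to rt
Reagents that add atoms: none
Why: Malonate alkylation (SN2) in which the sodium enolate of 1 attacks the primary allylic bromide at its CH2 terminus, and the product has no α-hydrogen left, so over-alkylation is impossible.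

Step 2
Reactants: 3 dimethyl 2-methyl-2-(3-methylbut-2-en-1-yl)propanedioate
Product: 4 2-methyl-2-(3-methylbut-2-en-1-yl)propanedioic acid
Conditions: KOH (5 equiv), MeOH/H2O, reflux; then aq. HCl, 0 °C
Reagents that add atoms: potassium hydroxide, [K+].[OH-]
Why: Ester saponification (BAc2) of a hindered dialkylmalonate with excess hydroxide at reflux, followed by cold acidification that frees the diacid without decarboxylation or hydration of the prenyl alkene.

Step 3
Reactants: 4 2-methyl-2-(3-methylbut-2-en-1-yl)propanedioic acid
Product: 5 2-methyl-2-(3-methylbut-2-en-1-yl)propanedioyl dichloride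
Conditions: (COCl)2 (2.5 equiv), DMF (cat.), CH2Cl2, 0 °C to rt; evaporate, use crude
Reagents that add atoms: oxalyl chloride, O=C(Cl)C(=O)Cl
Why: Acid chloride formation through Vilsmeier-type activation works at or below room temperature, the diacid has no α-hydrogen so no ketene can form, and the HCl escapes as gas before it can add to the trisubstituted alkene.

Step 4
Reactants: 5 2-methyl-2-(3-methylbut-2-en-1-yl)propanedioyl dichloride; 6 allyl acetate
Product: 7 diallyl 4-methyl-4-(3-methylbut-2-en-1-yl)-3,5-dioxoheptanedioate
Conditions: 6 (4.4 equiv), LiN(SiMe3)2 (4.4 equiv), THF, −78 °C; add 5, −78 °C; then cold 1 M HCl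
Reagents that add atoms: none
Why: Twofold crossed Claisen acylation of a preformed lithium ester enolate by an acid chloride, in which the excess enolate deprotonates each new keto-ester arm at once, so that the doubly enolised product has no electrophilic ester and cannot undergo a premature racemic ring closure before the cold acidic quench.

Step 5
Reactants: 7 diallyl 4-methyl-4-(3-methylbut-2-en-1-yl)-3,5-dioxoheptanedioate
Product: 8 allyl (3S)-2,4-dihydroxy-3-methyl-3-(3-methylbut-2-en-1-yl)-6-oxocyclohexa-1,4-diene-1-carboxylate
Conditions: Mg(OTf)2 (20 mol %), chiral 2,2'-(propane-2,2-diyl)bis(4-phenyl-4,5-dihydrooxazole) (22 mol %, the enantiomer that gives (3S)-8), N-methylmorpholine (1.5 equiv), 4 Å molecular sieves, CH2Cl2, 0 °C to rt; then cold aq. citric acid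
Reagents that add atoms: none
Why: Proposed new method: the ligand-bound divalent magnesium centre chelates the keto-ester arms of 7, N-methylmorpholine removes a proton from the methylene group of the arm that the chiral pocket exposes, and the resulting magnesium enolate carbon adds to the metal-activated ester carbonyl of the other arm, whose tetrahedral intermediate expels allyloxide and so forms the C1–C2 bond. The closest known reaction types are magnesium/amine soft-enolisation Claisen and Dieckmann condensations and magnesium bis(oxazoline)/amine-catalysed enantioselective Michael additions of β-keto esters, whereas a Dieckmann closure that selects between enantiotopic arms has not been shown. Ring A closes in the 6-exo-trig mode. The one new stereocentre, C4 (3S in the name of 8), is controlled by the twofold-symmetric phenyl-substituted ligand on magnesium, which decides through the unequal fit of the C4 methyl and prenyl groups which enantiotopic arm becomes the nucleophile. The step needs arm selectivity, C- over O-acylation and a silent background: the amine is too weak to enolise a keto ester that is not bound to magnesium, no free alkoxide can persist beside the strongly acidic product, and an enol lactone formed by O-attack remains an acyl donor that can revert and drain to the stabilised C-acyl enolate. That enolate does not reopen by retro-Claisen cleavage, so the configuration at C4 is kept, and the stoichiometric amine holds it as an ammonium salt so that magnesium can turn over.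

Step 6
Reactants: 8 allyl (3S)-2,4-dihydroxy-3-methyl-3-(3-methylbut-2-en-1-yl)-6-oxocyclohexa-1,4-diene-1-carboxylate; 9 butanoyl chloride
Product: 11 allyl (3S)-5-butanoyl-2,4-dihydroxy-3-methyl-3-(3-methylbut-2-en-1-yl)-6-oxocyclohexa-1,4-diene-1-carboxylate, via enol butanoate 10 (not isolated)
Conditions: 9 (1.1 equiv), Et3N (3 equiv), CH2Cl2, 0 °C; then DMAP (0.3 equiv), rt
Reagents that add atoms: none
Why: O-Acylation followed by DMAP-catalysed O-to-C acyl migration (Steglich-type rearrangement of a 1,3-dione enol ester, drawn for 10 as the C5–O ester) delivers the butanoyl group to C6, the only ring carbon that still carries hydrogen, because C2 is blocked by the allyl ester and C4 is quaternary and untouched.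

Step 7
Reactants: 11 allyl (3S)-5-butanoyl-2,4-dihydroxy-3-methyl-3-(3-methylbut-2-en-1-yl)-6-oxocyclohexa-1,4-diene-1-carboxylate
Product: 13 (4R)-2-butanoyl-3,5-dihydroxy-4-methyl-4-(3-methylbut-2-en-1-yl)cyclohexa-2,5-dien-1-one, via carboxylic acid 12 (not isolated)
Conditions: Pd(OAc)2 (5 mol %), PPh3 (20 mol %), HCO2H (2.5 equiv), Et3N (3 equiv), THF, rt to 40 °C; then aq. citric acid
Reagents that add atoms: none
Why: Tsuji-type palladium-catalysed deallylation in which zerovalent palladium formed in situ ionises the allyl ester, formate reduces the π-allylpalladium unit to propene so that it cannot C-allylate the ring, and the freed β-keto acid 12 loses CO2 under neutral conditions that spare the prenyl group and leave C4 configurationally intact, since C6 already carries the butanoyl group.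

Step 8
Reactants: 14 phloroglucinol; 15 hexanoyl chloride
Product: 16 1-(2,4,6-trihydroxyphenyl)hexan-1-one
Conditions: AlCl3 (3.5 equiv), PhNO2/CH2Cl2, 0 to 50 °C; then ice/aq. HCl
Reagents that add atoms: none
Why: Friedel–Crafts acylation of the threefold-symmetric, highly activated arene gives one mono-ketone, because the first acyl group, chelated to AlCl3, deactivates the ring toward a second acylation.

Step 9
Reactants: 16 1-(2,4,6-trihydroxyphenyl)hexan-1-one
Product: 17 1-(2,6-dihydroxy-4-methoxyphenyl)hexan-1-one
Conditions: Me2SO4 (1.0 equiv), K2CO3 (1.0 equiv), acetone, rt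
Reagents that add atoms: dimethyl sulfate, COS(=O)(=O)OC
Why: Williamson ether synthesis with one equivalent of base and electrophile methylates the 4-OH selectively, because it is para to the ketone, not hydrogen-bonded to it and the most acidic phenol, which leaves a symmetric ketone whose C3 and C5 are equivalent.

Step 10
Reactants: 13 (4R)-2-butanoyl-3,5-dihydroxy-4-methyl-4-(3-methylbut-2-en-1-yl)cyclohexa-2,5-dien-1-one; 17 1-(2,6-dihydroxy-4-methoxyphenyl)hexan-1-one
Product: 20 elaphopilosin B, via Mannich base 18 (not isolated), via methylene trione 19 (not isolated)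
Conditions: Me2N=CH2+ I− (1.05 equiv), CH2Cl2, rt; then 17 (2 equiv), NaOAc (1.5 equiv), MeCN, 60 °C
Reagents that add atoms: N,N-dimethylmethylideneammonium iodide (Eschenmoser's salt), C[N+](C)=C.[I-]
Why: Mannich reaction followed by amine elimination and Friedel–Crafts-type conjugate addition, in which C2 of 13 (the only free nucleophilic ring carbon) is aminomethylated, the Mannich base loses dimethylamine on warming, and the resulting methylene trione is captured by C3 of the electron-rich phenol 17, used in excess to suppress double alkylation, without any change at C4.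

Compound list
1 | dimethyl methylmalonate | COC(=O)C(C)C(=O)OC | starting material
2 | 1-bromo-3-methylbut-2-ene | CC(C)=CCBr | starting material
3 | dimethyl 2-methyl-2-(3-methylbut-2-en-1-yl)propanedioate | COC(=O)C(C)(CC=C(C)C)C(=O)OC | intermediate
4 | 2-methyl-2-(3-methylbut-2-en-1-yl)propanedioic acid | OC(=O)C(C)(CC=C(C)C)C(=O)O | intermediate
5 | 2-methyl-2-(3-methylbut-2-en-1-yl)propanedioyl dichloride | ClC(=O)C(C)(CC=C(C)C)C(Cl)=O | intermediate
6 | allyl acetate (prop-2-en-1-yl acetate) | CC(=O)OCC=C | starting material
7 | diallyl 4-methyl-4-(3-methylbut-2-en-1-yl)-3,5-dioxoheptanedioate (achiral) | C=CCOC(=O)CC(=O)C(C)(CC=C(C)C)C(=O)CC(=O)OCC=C | intermediate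
8 | allyl (3S)-2,4-dihydroxy-3-methyl-3-(3-methylbut-2-en-1-yl)-6-oxocyclohexa-1,4-diene-1-carboxylate | C=CCOC(=O)C1=C(O)[C@@](C)(CC=C(C)C)C(O)=CC1=O | intermediate
9 | butanoyl chloride | CCCC(=O)Cl | starting material
10 | allyl (3R)-4-(butanoyloxy)-2-hydroxy-3-methyl-3-(3-methylbut-2-en-1-yl)-6-oxocyclohexa-1,4-diene-1-carboxylate (enol butanoate) | C=CCOC(=O)C1=C(O)[C@@](C)(CC=C(C)C)C(OC(=O)CCC)=CC1=O | intermediate
11 | allyl (3S)-5-butanoyl-2,4-dihydroxy-3-methyl-3-(3-methylbut-2-en-1-yl)-6-oxocyclohexa-1,4-diene-1-carboxylate | C=CCOC(=O)C1=C(O)[C@@](C)(CC=C(C)C)C(O)=C(C(=O)CCC)C1=O | intermediate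
12 | (3S)-5-butanoyl-2,4-dihydroxy-3-methyl-3-(3-methylbut-2-en-1-yl)-6-oxocyclohexa-1,4-diene-1-carboxylic acid | OC(=O)C1=C(O)[C@@](C)(CC=C(C)C)C(O)=C(C(=O)CCC)C1=O | intermediate
13 | (4R)-2-butanoyl-3,5-dihydroxy-4-methyl-4-(3-methylbut-2-en-1-yl)cyclohexa-2,5-dien-1-one | O=C1C=C(O)[C@@](C)(CC=C(C)C)C(O)=C1C(=O)CCC | intermediate
14 | phloroglucinol | Oc1cc(O)cc(O)c1 | starting material
15 | hexanoyl chloride | CCCCCC(=O)Cl | starting material
16 | 1-(2,4,6-trihydroxyphenyl)hexan-1-one | CCCCCC(=O)c1c(O)cc(O)cc1O | intermediate
17 | 1-(2,6-dihydroxy-4-methoxyphenyl)hexan-1-one | CCCCCC(=O)c1c(O)cc(OC)cc1O | intermediate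
18 | (4R)-2-butanoyl-6-[(dimethylamino)methyl]-3,5-dihydroxy-4-methyl-4-(3-methylbut-2-en-1-yl)cyclohexa-2,5-dien-1-one (Mannich base) | CN(C)CC1=C(O)[C@@](C)(CC=C(C)C)C(O)=C(C(=O)CCC)C1=O | intermediate
19 | (6S)-4-butanoyl-5-hydroxy-6-methyl-6-(3-methylbut-2-en-1-yl)-2-methylidenecyclohex-4-ene-1,3-dione (methylene trione) | C=C1C(=O)[C@@](C)(CC=C(C)C)C(O)=C(C(=O)CCC)C1=O | intermediate
20 | elaphopilosin B, (4R)-2-butanoyl-6-[(3-hexanoyl-2,4-dihydroxy-6-methoxyphenyl)methyl]-3,5-dihydroxy-4-methyl-4-(3-methylbut-2-en-1-yl)cyclohexa-2,5-dien-1-one | CCCCCC(=O)c1c(O)cc(OC)c(CC2=C(O)[C@@](C)(CC=C(C)C)C(O)=C(C(=O)CCC)C2=O)c1O | target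

Total step count: 10. Longest linear sequence: 8 steps (steps 1 to 7, then step 10); the aryl ketone 17 is made in 2 steps (8 and 9) and joins at step 10.

Steps most likely to fail

Step 5. The chiral magnesium chelate may discriminate poorly between the two enantiotopic arms, the chelating trione enolate may hold the metal and stop turnover, or liberated allyl alcohol may cleave the substrate at the quaternary carbon by retro-Claisen attack. Fallback from 7 by known chemistry: a conventional Dieckmann condensation with sodium allyloxide (1.1 equiv, from NaH and allyl alcohol) in THF at room temperature should give the racemic allyl 2,4-dihydroxy-3-methyl-3-(3-methylbut-2-en-1-yl)-6-oxocyclohexa-1,4-diene-1-carboxylate F1. This strongly acidic enol is then resolved classically: salt formation with one enantiomer of 1-phenylethylamine (the enantiomer that gives the less soluble salt with the needed acid is chosen by trial) and recrystallisation should give the diastereomerically pure 1-phenylethylammonium enolate of the (3S) acid F2. Treatment with cold dilute acid returns to the route at 8.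

Step 4. The second acylation at the hindered, neopentyl-type acyl chloride may stall, or the first-formed keto-ester enolate may be O-acylated intramolecularly by the remaining acid chloride. Fallback from 4: activation of the diacid with 1,1'-carbonyldiimidazole (2.2 equiv, THF, rt) should give the bis(acyl imidazole) 1,3-di(imidazol-1-yl)-2-methyl-2-(3-methylbut-2-en-1-yl)propane-1,3-dione F3. Reaction of F3 with the magnesium salt of allyl hydrogen malonate (from the half-ester, MgCl2 and Et3N in THF) is a decarboxylative Claisen condensation of the Masamune–Brooks type. Quenching into cold dilute acid as soon as F3 is consumed returns to the route at 7.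

Step 10. The methylene bridge may scramble by retro-Michael cleavage to give symmetric dimers, the arene may be alkylated at both C3 and C5, or the methylene trione may condense with unreacted 13. Fallback from 17 with the roles of the partners reversed: Mannich reaction of 17 with aqueous formaldehyde and dimethylamine (1 equiv each, EtOH, rt) should give the mono-aminomethyl ketone 1-{3-[(dimethylamino)methyl]-2,6-dihydroxy-4-methoxyphenyl}hexan-1-one F4. Heating F4 with 13 in toluene at about 90 °C expels dimethylamine to form an ortho-quinone methide of the arene, which the C2 enol carbon of 13 captures, returning to the route at 20.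

Further compounds
F1 | step 5 | racemic allyl 2,4-dihydroxy-3-methyl-3-(3-methylbut-2-en-1-yl)-6-oxocyclohexa-1,4-diene-1-carboxylate | C=CCOC(=O)C1=C(O)C(C)(CC=C(C)C)C(O)=CC1=O
F2 | step 5 | 1-phenylethylammonium enolate of allyl (3S)-2,4-dihydroxy-3-methyl-3-(3-methylbut-2-en-1-yl)-6-oxocyclohexa-1,4-diene-1-carboxylate (one amine enantiomer, its stereocentre left unspecified in the SMILES) | CC([NH3+])c1ccccc1.C=CCOC(=O)C1=C([O-])[C@@](C)(CC=C(C)C)C(O)=CC1=O
F3 | step 4 | 1,3-di(imidazol-1-yl)-2-methyl-2-(3-methylbut-2-en-1-yl)propane-1,3-dione | O=C(n1ccnc1)C(C)(CC=C(C)C)C(=O)n1ccnc1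
F4 | step 10 | 1-{3-[(dimethylamino)methyl]-2,6-dihydroxy-4-methoxyphenyl}hexan-1-one | CCCCCC(=O)c1c(O)cc(OC)c(CN(C)C)c1O
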